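## Structural features

The target is a spiro[5.5]undecane of the chamigrene type (chamigrene numbering throughout: ring B = C1–C6, ring A = C6–C11, C14 = exocyclic methylene carbon on C7). Ring A carries the C7 methylene, a gem-dimethyl group at C11 and a secondary bromide at C10; ring B carries a secondary bromide at C2 next to a methyl-bearing tertiary alcohol at C3. The rings share only the quaternary carbon C6, which lies between the fully substituted C11 and the sp2 carbon C7. The four stereocentres are (2R,3R,6R,10S): C2 and C3 are contiguous and trans, C10 is 1,3 to C6, and C6 is stereogenic only because its two ring B arms differ, the C1 arm lying on the same side of ring A as the C10 bromine. In the ring B chair that keeps C11 equatorial, Br at C2 and OH at C3 are both equatorial, so the bromohydrin is not the product of a simple trans-diaxial opening. Fragile groups are the neopentyl C10–Br bond (low-valent metals, elimination), the β-bromo tertiary alcohol (epoxide closure with base) and the exocyclic alkene (acid-induced migration). The real difficulty is the congested spiro centre with a defined sense relative to remote C10, followed by face and site control in the bromohydrin. The key step uses the fact that C1–C2(=O)–C5 on C6 is a spiro-fused cyclobutanone and C3–C4 a two-carbon alkyne unit, so C6 becomes stereogenic only when one of the two C2–CH2 bonds is broken.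

## Logic of the disconnections

24 to 23: the C2–Br and C3–O bonds are cut. Their trans relationship is the retron of bromonium opening by water. This removes two stereocentres and both ring B heteroatoms. The forward step must address the trisubstituted C2=C3 alkene rather than C7=C14, deliver bromine anti to C7 and let water open at C3.

23 to 22: the C7=C14 bond is cut to a carbonyl group, because C7 needs oxygen earlier in the route. The forward step must methylenate a hindered, enolisable ketone without base.

22 to 21 to 20: oxidation level and protection at C7 are adjusted. C7 is carried as a silyl ether rather than a ketone through the nickel step and the enone chemistry. A C7 ketone would put an enolisable C8 five atoms from the enone β-carbon C4 (intramolecular Michael addition) and would compete as a second carbonyl group. The forward steps are a desilylation and an oxidation that leave the alkene and the bromide untouched.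

20 to 19 to 18: the C2–H and C4–H bonds are traced back to a C2 carbonyl with a C3=C4 alkene. A reductive 1,3-transposition through the sulfonylhydrazone removes the oxygen and moves the alkene to C2=C3 in one operation. The forward reduction must add hydride 1,2 and spare the C–Br bond.

18 to 17: the C4–H bond is traced back to C4–Si. Silicon is only the regiocontrol element of the alkyne and must leave a tetrasubstituted, electron-poor alkene carbon without loss of the O-silyl group. For that reason the silyl group is benzyldimethylsilyl, which fluoride cleaves under mild conditions, and not trimethylsilyl.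

17 to 13 + 16 (key): the C2–C3 and C4–C5 bonds are cut. Ring B collapses to a four-membered ketone and C6 loses its stereogenicity. The forward step must break the C2–CH2 bond of the arm trans to the C10 bromine (that arm becomes C5) and place the methyl-bearing alkyne carbon on C2. The configurations of 13, 17 and 24 were re-derived and agree with this requirement; no connectivity needed correction.

16 to 14 + 15: the Si–C(sp) bond is cut, a routine silylation of an alkynyl Grignard reagent.

13 to 9 + 10 (through 11 and 12): the C6–C and CH2–C(=O) bonds of the four-membered ring are cut, together with two C–Cl bonds, the retron of a ketene [2+2] cycloaddition. The forward step must add to a 1,1-disubstituted alkene flanked by two substituted carbons, which calls for the most electrophilic ketene.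

9 to 8 to 7: the O–Si and C7–H bonds are cut. The enone is too electron-poor for a ketene, so it is reduced and the alcohol masked.

7 to 6 to 5: C6=CH2 is traced to a β-acetoxy ketone and the C7 carbonyl to the exocyclic alkene.

5 to 4: the C6–C11 bond of ring A is cut, the retron of a bromonium-initiated cation–olefin cyclisation. The bromonium ion must be generated without loss of configuration.

4 to 3 to 2 to 1: the C–Cl, C–Br and epoxide C–O bonds are cut. Absolute configuration is introduced by a catalytic epoxidation and passed on by one inversion at C10.

## Other disconnections considered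

Alternative 1: The cut is the C6–C11 bond of ring A, which opens the spirocycle to the monocyclic triene (E)-γ-bisabolene A1. In the forward sense a vanadium-dependent bromoperoxidase, with bromide and peroxide as co-substrates, would deliver electrophilic bromine to C10=C11. C6 of the tetrasubstituted alkene would attack C11 and a C14 proton would be lost, giving 10-bromo-β-chamigrene A2, which is identical with 23.
- In favour: ring A, C6 and C10 would be formed in one operation from a C15 hydrocarbon without protecting groups. The relative configuration of C6 and C10 would follow from the alkene geometry through a chair transition state. On step economy this is clearly the better plan, and on C6/C10 relative control it is at least the equal of the chosen one.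
- Against: A1 has three nucleophilic alkenes, and the tetrasubstituted one is the most electron-rich. Such enzymes often release diffusible hypobromite-level bromine, so control of absolute configuration and of proton loss is not assured. Geometrically pure A1 is not a commodity.
- Comparison: both plans pass through the same late compound. The chosen plan is longer but takes its absolute configuration from a defined epoxide and relays it by stereospecific steps.

Alternative 2: The cuts are C5–C6 and C1=C2 of the spiro enone A5, leading back to bromo-γ-cyclocitral A3 and methyl vinyl ketone A4. The exocyclic dienolate of A3 would add through C6 to A4, and aldol condensation of the methyl ketone with the aldehyde would close ring B.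
- In favour: A3 would come from 5 by deacetylation and oxidation. The C7 methylene from the cyclisation would be kept, so ozonolysis, re-methylenation and the nickel step near a C–Br bond would all disappear. This is the better plan on step economy. The C3 carbonyl of A5 is well placed for methyl addition.
- Against: C6 is the most hindered position of the dienolate and must react in preference to C14. Base can move the exocyclic double bond of A3 into conjugation with the aldehyde and remove the nucleophile. The facial selectivity at C6 would rest on substrate bias alone.
- Comparison: the later installation of the C2 bromide and C3 carbinol under substrate control would be no easier than the bromohydrin step of the chosen plan (equal). The chosen plan keeps a catalyst handle on C6.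

Alternative 3: The cut is the C2–C3 bond of the α-ketol A7, leading back to the keto aldehyde A6. A chiral triazolium-derived carbene would convert the C2 aldehyde into an acyl anion equivalent that adds to the C3 methyl ketone.
- In favour: the C3 tertiary alcohol would be set directly under catalyst control. That is superior to the chosen plan, where C3–O arises last under substrate control. The closure is metal-free, mild and compatible with the bromide and the exocyclic alkene.
- Against: C6 must already carry two different arms in the right sense, so the hard problem is moved into the synthesis of A6 and not solved. The C2 carbonyl of A7 would then have to become a C–Br bond of defined configuration next to a tertiary alcohol, where epoxide formation competes.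
- Comparison: the chosen plan forms ring B and C6 in one event, whereas this one forms ring B and C3. Step economy would probably be worse.

Key step: step 10

Assumption: reduction of 7 is taken to give the C7 epimer with oxygen cis to bromine (hydride anti to the axial C11 methyl group); the centre is oxidised again in step 15, so only uniformity matters.

Assumption: 12 is drawn as the epimer expected from ring closure at C6 anti to the axial C11 methyl and C7 silyloxy groups; this centre loses its stereogenicity on dechlorination.

Assumption: the phosphoramidite ligand is used as the enantiomer matched to 13; the sense cannot be derived from first principles and one calibration run settles the choice.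

## Steps

Step 1
Reactants: 1 geranyl acetate [(2E)-3,7-dimethylocta-2,6-dien-1-yl acetate]
Product: 2 (2E)-5-[(2R)-3,3-dimethyloxiran-2-yl]-3-methylpent-2-en-1-yl acetate
Conditions: D-fructose-derived Shi ketone (0.3 equiv), KHSO5 (Oxone), K2CO3, Bu4NHSO4, Na2B4O7 buffer, MeCN/CH2(OMe)2/H2O, 0 °C
Reagents that add atoms: potassium peroxymonosulfate, [K+].OOS(=O)(=O)[O-]
Why: Shi asymmetric epoxidation; the distal trisubstituted alkene is more electron-rich than the acetate-deactivated allylic one, and the spiro transition state of the D-fructose-derived dioxirane should give the (R)-epoxide.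

Step 2
Reactants: 2 (2E)-5-[(2R)-3,3-dimethyloxiran-2-yl]-3-methylpent-2-en-1-yl acetate
Product: 3 (2E,6S)-6-bromo-7-hydroxy-3,7-dimethyloct-2-en-1-yl acetate
Conditions: Li2NiBr4, THF, 0 °C to rt; pH 7 buffer
Reagents that add atoms: dilithium tetrabromonickelate, [Li+].[Li+].Br[Ni-2](Br)(Br)Br
Why: SN2 opening of a trisubstituted epoxide by soft bromide at the less substituted carbon; inversion there turns the (R)-epoxide carbon into the (S)-bromide that becomes C10.

Step 3
Reactants: 3 (2E,6S)-6-bromo-7-hydroxy-3,7-dimethyloct-2-en-1-yl acetate
Product: 4 (2E,6S)-6-bromo-7-chloro-3,7-dimethyloct-2-en-1-yl acetate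
Conditions: SOCl2, CH2Cl2, −20 to 0 °C
Reagents that add atoms: thionyl chloride, O=S(Cl)Cl
Why: Chlorodehydroxylation of a tertiary alcohol through its chlorosulfite; ionisation is assisted by the neighbouring bromine and chloride returns to the tertiary carbon, so the C–Br centre is untouched.

Step 4
Reactants: 4 (2E,6S)-6-bromo-7-chloro-3,7-dimethyloct-2-en-1-yl acetate
Product: 5 [(1R,3S)-3-bromo-2,2-dimethyl-6-methylidenecyclohexyl]methyl acetate
Conditions: (CF3)2CHOH, NaHCO3 (solid), rt
Reagents that add atoms: none
Why: Solvolysis of the tertiary chloride in the ionising, non-nucleophilic solvent gives the bromonium ion with retention of the bromide configuration (enantiospecific bromonium-initiated cation–olefin cyclisation); the (E)-alkene closes ring A through a chair with bromine and the acetoxymethyl arm equatorial (cis), and loss of a methyl proton gives the exocyclic alkene. Endocyclic alkene isomers are expected alongside and are removed after step 5, since only 5 can give 7.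

Step 5
Reactants: 5 [(1R,3S)-3-bromo-2,2-dimethyl-6-methylidenecyclohexyl]methyl acetate
Product: 7 (4S)-4-bromo-3,3-dimethyl-2-methylidenecyclohexan-1-one, via keto acetate 6 (not isolated)
Conditions: O3, CH2Cl2/MeOH, −78 °C; Me2S, −78 °C to rt; then DBU, CH2Cl2, 0 °C
Reagents that add atoms: ozone, [O-][O+]=O
Why: Ozonolysis turns the exocyclic alkene into the C7 ketone, and E1cB loss of acetate from the β-acetoxy ketone gives the α-methylene ketone; the acetoxymethyl-bearing stereocentre is erased.

Step 6
Reactants: 7 (4S)-4-bromo-3,3-dimethyl-2-methylidenecyclohexan-1-one
Product: 8 (1R,4S)-4-bromo-3,3-dimethyl-2-methylidenecyclohexan-1-ol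
Conditions: i-Bu2AlH, CH2Cl2, −78 °C; aq. potassium sodium tartrate
Reagents that add atoms: none
Why: 1,2-Reduction of the enone by the aluminium hydride; approach anti to the axial C11 methyl group should give the alcohol cis to bromine. The electron-rich allylic alcohol is needed because the enone itself does not add ketenes.

Step 7
Reactants: 8 (1R,4S)-4-bromo-3,3-dimethyl-2-methylidenecyclohexan-1-ol
Product: 9 tert-butyl{[(1R,4S)-4-bromo-3,3-dimethyl-2-methylidenecyclohexyl]oxy}dimethylsilane
Conditions: TBSOTf, 2,6-lutidine, CH2Cl2, −78 to 0 °C
Reagents that add atoms: tert-butyldimethylsilyl trifluoromethanesulfonate, CC(C)(C)[Si](C)(C)OS(=O)(=O)C(F)(F)F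
Why: Silylation of the hindered secondary alcohol; the silyl ether prevents O-acylation by the ketene and, unlike an alkyl ether, is too poor a nucleophile for a ketene Claisen pathway.

Step 8
Reactants: 9 tert-butyl{[(1R,4S)-4-bromo-3,3-dimethyl-2-methylidenecyclohexyl]oxy}dimethylsilane; 10 trichloroacetyl chloride
Product: 13 (6S,9R)-6-bromo-9-[(tert-butyldimethylsilyl)oxy]-5,5-dimethylspiro[3.5]nonan-2-one, via dichloroketene 11 (not isolated), via dichlorocyclobutanone 12 (not isolated)
Conditions: Zn(Cu), Et2O/DME, rt, ultrasound; then Zn, AcOH, rt
Reagents that add atoms: none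
Why: Zinc dechlorination of 10 gives dichloroketene, which adds [2+2] to the 1,1-disubstituted alkene with the carbonyl carbon on the terminal CH2 and the CCl2 carbon on the ring carbon (the normal ketene regiochemistry); zinc in acetic acid then removes both α-chlorines and leaves the unactivated secondary bromide. After dechlorination the spiro carbon carries two identical CH2 arms, so its configuration in 12 is of no consequence.

Step 9
Reactants: 14 1-propynylmagnesium bromide (CH3C≡CMgBr); 15 benzylchlorodimethylsilane
Product: 16 benzyldimethyl(prop-1-yn-1-yl)silane
Conditions: THF, 0 °C to rt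
Reagents that add atoms: none
Why: Substitution at silicon by an alkynyl Grignard reagent; the benzyldimethylsilyl group steers the alkyne like trimethylsilyl but can later be cleaved from an alkene carbon by fluoride at 0 °C.

Step 10
Reactants: 13 (6S,9R)-6-bromo-9-[(tert-butyldimethylsilyl)oxy]-5,5-dimethylspiro[3.5]nonan-2-one; 16 benzyldimethyl(prop-1-yn-1-yl)silane
Product: 17 (6R,7R,10S)-4-(benzyldimethylsilyl)-10-bromo-7-[(tert-butyldimethylsilyl)oxy]-3,11,11-trimethylspiro[5.5]undec-3-en-2-one
Conditions: Ni(cod)2 (10 mol %), phosphoramidite from BINOL and bis(1-phenylethyl)amine (20 mol %; all-like diastereomer, of the enantiomeric series that gives 17), toluene, 80 °C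
Reagents that add atoms: none
Why: Zerovalent nickel couples the strained ketone and the alkyne oxidatively to a spiro oxanickelacyclopentene in which C2–C3 is formed and the silyl-bearing C4 is bonded to nickel, the usual regiochemistry of silylalkynes. Strain-driven β-carbon elimination then breaks one C2–CH2 bond to give a seven-membered alkyl(alkenyl)nickel species, and C(sp2)–C(sp3) reductive elimination forms C4–C5 and returns zerovalent nickel. The closest known reaction is the nickel-catalysed intermolecular insertion of internal alkynes into 3,3-disubstituted cyclobutanones to give cyclohex-2-enones, including ligand-controlled desymmetrising versions. Ring B is closed as a formal [4+2] ring expansion, the closure itself being the reductive elimination from the nickelacycle. The only new stereocentre, C6, is set by the choice between its two diastereotopic methylene arms, because the arm whose bond to C2 is cleaved becomes C5; the chiral ligand is the controlling element, and the axial C7 silyloxy group and the C11 methyl groups, which flank the arm cis to bromine, are expected to act in the same direction. The step needs site selectivity for the arm trans to the C10 bromine (ligand), the regiochemistry C3 = methyl and C4 = silyl (silicon) and chemoselectivity for the four-membered ketone over the secondary C–Br bond (hindered neopentyl bromide, no reductant present). The quaternary C6 leaves the alkylnickel intermediate without a β-hydrogen, and with C7 masked there is no second carbonyl group.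

Step 11
Reactants: 17 (6R,7R,10S)-4-(benzyldimethylsilyl)-10-bromo-7-[(tert-butyldimethylsilyl)oxy]-3,11,11-trimethylspiro[5.5]undec-3-en-2-one
Product: 18 (6S,7R,10S)-10-bromo-7-[(tert-butyldimethylsilyl)oxy]-3,11,11-trimethylspiro[5.5]undec-3-en-2-one
Conditions: Bu4NF (2.2 equiv), THF, 0 °C, 15 min
Reagents that add atoms: none
Why: Fluoride-triggered protodesilylation of an alkenyl benzyldimethylsilane: fluoride expels the benzyl group from silicon, and the resulting fluorosilane is cleaved from the electron-poor alkene carbon with protonation at C4. The neopentyl secondary O-silyl ether should survive the short exposure at 0 °C; the C6 descriptor changes only because the priorities change.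

Step 12
Reactants: 18 (6S,7R,10S)-10-bromo-7-[(tert-butyldimethylsilyl)oxy]-3,11,11-trimethylspiro[5.5]undec-3-en-2-one
Product: 19 N'-[(2E,6S,7R,10S)-10-bromo-7-[(tert-butyldimethylsilyl)oxy]-3,11,11-trimethylspiro[5.5]undec-3-en-2-ylidene]-4-methylbenzenesulfonohydrazide
Conditions: TsNHNH2, EtOH, 50 °C
Reagents that add atoms: 4-methylbenzenesulfonohydrazide, Cc1ccc(cc1)S(=O)(=O)NN
Why: Condensation of the only carbonyl group with the sulfonyl hydrazide; the C=N geometry is immaterial.

Step 13
Reactants: 19 N'-[(2E,6S,7R,10S)-10-bromo-7-[(tert-butyldimethylsilyl)oxy]-3,11,11-trimethylspiro[5.5]undec-3-en-2-ylidene]-4-methylbenzenesulfonohydrazide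
Product: 20 (6S,7R,10S)-10-bromo-7-[(tert-butyldimethylsilyl)oxy]-3,11,11-trimethylspiro[5.5]undec-2-ene
Conditions: catecholborane, CHCl3, 0 °C; then NaOAc·3H2O, reflux
Reagents that add atoms: none
Why: Kabalka reduction of an α,β-unsaturated tosylhydrazone: hydride adds to C2, loss of sulfinate gives an allylic diazene, and its retro-ene loss of N2 delivers hydrogen to C4 and moves the alkene to C2=C3. No stereocentre is formed and the alkyl bromide is inert to the borane.

Step 14
Reactants: 20 (6S,7R,10S)-10-bromo-7-[(tert-butyldimethylsilyl)oxy]-3,11,11-trimethylspiro[5.5]undec-2-ene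
Product: 21 (6S,7R,10S)-10-bromo-3,11,11-trimethylspiro[5.5]undec-2-en-7-ol
Conditions: HF·pyridine, THF/pyridine, 0 °C to rt
Reagents that add atoms: none
Why: Non-basic fluoride cleavage of the silyl ether, chosen so that the secondary bromide is not exposed to a base.

Step 15
Reactants: 21 (6S,7R,10S)-10-bromo-3,11,11-trimethylspiro[5.5]undec-2-en-7-ol
Product: 22 (6S,10S)-10-bromo-3,11,11-trimethylspiro[5.5]undec-2-en-7-one
Conditions: Dess–Martin periodinane, pyridine, CH2Cl2, 0 °C to rt
Reagents that add atoms: none
Why: Dess–Martin oxidation of the secondary alcohol under buffered conditions that leave the trisubstituted alkene and the bromide untouched; the auxiliary C7 stereocentre is removed.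

Step 16
Reactants: 22 (6S,10S)-10-bromo-3,11,11-trimethylspiro[5.5]undec-2-en-7-one
Product: 23 (6R,10S)-10-bromo-3,11,11-trimethyl-7-methylidenespiro[5.5]undec-2-ene (10-bromo-β-chamigrene)
Conditions: Cp2TiMe2, toluene/THF, 70 °C, dark
Reagents that add atoms: dimethyltitanocene, C[Ti](C)(C1C=CC=C1)C1C=CC=C1
Why: Petasis methylenation; the titanium methylidene formed on heating is non-basic and olefinates hindered, enolisable ketones next to a quaternary carbon without touching the alkyl bromide.

Step 17
Reactants: 23 (6R,10S)-10-bromo-3,11,11-trimethyl-7-methylidenespiro[5.5]undec-2-ene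
Product: 24 (2R,3R,6R,10S)-2,10-dibromo-3,11,11-trimethyl-7-methylidenespiro[5.5]undecan-3-ol
Conditions: NBS, acetone/H2O (4:1), 0 °C
Reagents that add atoms: N-bromosuccinimide, O=C1CCC(=O)N1Br; water, O
Why: Bromohydrin formation; Br+ should go to the more electron-rich trisubstituted C2=C3 alkene and not to the hindered C7=C14, from the face anti to C7 (axial on ring B). Water then opens the unsymmetrical bromonium ion at the tertiary C3 from the opposite face (anti, Markovnikov), which sets C2 (R) and C3 (R).

## Compound list

1 | geranyl acetate | CC(=O)OC/C=C(\C)CCC=C(C)C | starting material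
2 | (2E)-5-[(2R)-3,3-dimethyloxiran-2-yl]-3-methylpent-2-en-1-yl acetate | CC(=O)OC/C=C(\C)CC[C@H]1OC1(C)C | intermediate
3 | (2E,6S)-6-bromo-7-hydroxy-3,7-dimethyloct-2-en-1-yl acetate | CC(=O)OC/C=C(\C)CC[C@H](Br)C(C)(C)O | intermediate
4 | (2E,6S)-6-bromo-7-chloro-3,7-dimethyloct-2-en-1-yl acetate | CC(=O)OC/C=C(\C)CC[C@H](Br)C(C)(C)Cl | intermediate
5 | [(1R,3S)-3-bromo-2,2-dimethyl-6-methylidenecyclohexyl]methyl acetate | C=C1CC[C@H](Br)C(C)(C)[C@@H]1COC(C)=O | intermediate
6 | [(1R,3S)-3-bromo-2,2-dimethyl-6-oxocyclohexyl]methyl acetate | O=C1CC[C@H](Br)C(C)(C)[C@@H]1COC(C)=O | intermediate (not isolated)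
7 | (4S)-4-bromo-3,3-dimethyl-2-methylidenecyclohexan-1-one | O=C1CC[C@H](Br)C(C)(C)C1=C | intermediate
8 | (1R,4S)-4-bromo-3,3-dimethyl-2-methylidenecyclohexan-1-ol | O[C@@H]1CC[C@H](Br)C(C)(C)C1=C | intermediate
9 | tert-butyl{[(1R,4S)-4-bromo-3,3-dimethyl-2-methylidenecyclohexyl]oxy}dimethylsilane | CC(C)(C)[Si](C)(C)O[C@@H]1CC[C@H](Br)C(C)(C)C1=C | intermediate
10 | trichloroacetyl chloride | O=C(Cl)C(Cl)(Cl)Cl | starting material
11 | dichloroketene | O=C=C(Cl)Cl | intermediate (not isolated)
12 | (4R,6S,9R)-6-bromo-9-[(tert-butyldimethylsilyl)oxy]-1,1-dichloro-5,5-dimethylspiro[3.5]nonan-2-one | CC(C)(C)[Si](C)(C)O[C@@H]1CC[C@H](Br)C(C)(C)[C@@]12C(Cl)(Cl)C(=O)C2 | intermediate (not isolated)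
13 | (6S,9R)-6-bromo-9-[(tert-butyldimethylsilyl)oxy]-5,5-dimethylspiro[3.5]nonan-2-one | CC(C)(C)[Si](C)(C)O[C@@H]1CC[C@H](Br)C(C)(C)C12CC(=O)C2 | intermediate
14 | 1-propynylmagnesium bromide | CC#C[Mg]Br | starting material
15 | benzylchlorodimethylsilane | C[Si](C)(Cl)Cc1ccccc1 | starting material
16 | benzyldimethyl(prop-1-yn-1-yl)silane | CC#C[Si](C)(C)Cc1ccccc1 | intermediate
17 | (6R,7R,10S)-4-(benzyldimethylsilyl)-10-bromo-7-[(tert-butyldimethylsilyl)oxy]-3,11,11-trimethylspiro[5.5]undec-3-en-2-one | CC(C)(C)[Si](C)(C)O[C@@H]1CC[C@H](Br)C(C)(C)[C@@]12CC([Si](C)(C)Cc3ccccc3)=C(C)C(=O)C2 | intermediate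
18 | (6S,7R,10S)-10-bromo-7-[(tert-butyldimethylsilyl)oxy]-3,11,11-trimethylspiro[5.5]undec-3-en-2-one | CC(C)(C)[Si](C)(C)O[C@@H]1CC[C@H](Br)C(C)(C)[C@@]12CC=C(C)C(=O)C2 | intermediate
19 | (E)-4-methylbenzenesulfonylhydrazone of 18 | CC(C)(C)[Si](C)(C)O[C@@H]1CC[C@H](Br)C(C)(C)[C@@]12CC=C(C)C(=N/NS(=O)(=O)c3ccc(C)cc3)/C2 | intermediate
20 | (6S,7R,10S)-10-bromo-7-[(tert-butyldimethylsilyl)oxy]-3,11,11-trimethylspiro[5.5]undec-2-ene | CC(C)(C)[Si](C)(C)O[C@@H]1CC[C@H](Br)C(C)(C)[C@@]12CCC(C)=CC2 | intermediate
21 | (6S,7R,10S)-10-bromo-3,11,11-trimethylspiro[5.5]undec-2-en-7-ol | O[C@@H]1CC[C@H](Br)C(C)(C)[C@@]12CCC(C)=CC2 | intermediate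
22 | (6S,10S)-10-bromo-3,11,11-trimethylspiro[5.5]undec-2-en-7-one | O=C1CC[C@H](Br)C(C)(C)[C@@]12CCC(C)=CC2 | intermediate
23 | (6R,10S)-10-bromo-3,11,11-trimethyl-7-methylidenespiro[5.5]undec-2-ene | C=C1CC[C@H](Br)C(C)(C)[C@@]12CCC(C)=CC2 | intermediate
24 | (2R,3R,6R,10S)-2,10-dibromo-3,11,11-trimethyl-7-methylidenespiro[5.5]undecan-3-ol | C=C1CC[C@H](Br)C(C)(C)[C@@]12CC[C@@](C)(O)[C@H](Br)C2 | target

## Step count and least certain steps

Total: 17 steps. Longest linear sequence: 16 steps (steps 1–8 and 10–17); step 9 is a one-step side branch.

Step 10 (key step). The most likely failure is weak discrimination between the two methylene arms of 13, so that both C6 configurations form. The substrate bias comes from ring A conformers of similar energy and the ligand effect on this substrate is untested. A second risk is catalyst loss by halogen abstraction from the secondary C–Br bond by zerovalent nickel at 80 °C.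

Step 2. The most likely failure is bromide attack at the tertiary epoxide carbon or a Lewis-acid-induced epoxide rearrangement. Either puts bromine on the wrong carbon and breaks the stereochemical relay, because only inversion at the secondary carbon transfers the configuration. The fallback reverses the order of halogen introduction. It sets out from 2, which is opened with HCl in Et2O at −20 °C at the tertiary carbon to give (2E,6R)-7-chloro-6-hydroxy-3,7-dimethyloct-2-en-1-yl acetate F1. Tf2O and pyridine give (2E,6R)-7-chloro-3,7-dimethyl-6-[(trifluoromethanesulfonyl)oxy]oct-2-en-1-yl acetate F2, and Bu4NBr displaces the triflate with inversion. The route is rejoined at 4, and step 3 is no longer needed.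

Step 8. The most likely failure is slow cycloaddition at the alkene, which is flanked by a quaternary carbon and a silyloxy-bearing carbon; ketene oligomerisation and ZnCl2-induced loss of the allylic silyl ether would then take over. The fallback uses a more electrophilic two-carbon partner and needs no dechlorination. It sets out from 9, which is heated with N,N-dimethylacetamide, Tf2O and 2,4,6-collidine in ClCH2CH2Cl (keteniminium [2+2]) to give N-[(6S,9R)-6-bromo-9-[(tert-butyldimethylsilyl)oxy]-5,5-dimethylspiro[3.5]nonan-2-ylidene]-N-methylmethanaminium trifluoromethanesulfonate F3. Aqueous hydrolysis rejoins the route at 13.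

Step 17. The most likely failure is opening of the bromonium ion at the secondary C2 in the trans-diaxial mode, which the ground-state chair of ring B favours, so that the regioisomeric bromohydrin accompanies 24. The target is the diequatorial isomer and must form through a non-chair opening at C3. Reaction through the bromonium ion on the face syn to C7 is a second leak. The fallback corrects the site of bromine by substitution instead of addition and sets out from 23.
- NBS/H2O gives crude 24 together with (2S,3S,6R,10S)-3,10-dibromo-3,11,11-trimethyl-7-methylidenespiro[5.5]undecan-2-ol F4.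
- K2CO3 in MeOH converts both into one compound, (2S,3R,6R,10S)-10-bromo-2,3-epoxy-3,11,11-trimethyl-7-methylidenespiro[5.5]undecane F5, with the oxirane oxygen on the ring B face syn to C7.
- Li2NiBr4 in THF opens F5 at the secondary C2 with inversion, and the route is rejoined at 24.

## Further compounds

F1 | step 2 | (2E,6R)-7-chloro-6-hydroxy-3,7-dimethyloct-2-en-1-yl acetate | CC(=O)OC/C=C(\C)CC[C@@H](O)C(C)(C)Cl
F2 | step 2 | (2E,6R)-7-chloro-3,7-dimethyl-6-[(trifluoromethanesulfonyl)oxy]oct-2-en-1-yl acetate | CC(=O)OC/C=C(\C)CC[C@@H](OS(=O)(=O)C(F)(F)F)C(C)(C)Cl
F3 | step 8 | N-[(6S,9R)-6-bromo-9-[(tert-butyldimethylsilyl)oxy]-5,5-dimethylspiro[3.5]nonan-2-ylidene]-N-methylmethanaminium trifluoromethanesulfonate | CC(C)(C)[Si](C)(C)O[C@@H]1CC[C@H](Br)C(C)(C)C12CC(=[N+](C)C)C2.[O-]S(=O)(=O)C(F)(F)F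
F4 | step 17 | (2S,3S,6R,10S)-3,10-dibromo-3,11,11-trimethyl-7-methylidenespiro[5.5]undecan-2-ol | C=C1CC[C@H](Br)C(C)(C)[C@@]12CC[C@](C)(Br)[C@@H](O)C2
F5 | step 17 | (2S,3R,6R,10S)-10-bromo-2,3-epoxy-3,11,11-trimethyl-7-methylidenespiro[5.5]undecane | C=C1CC[C@H](Br)C(C)(C)[C@@]12CC[C@@]3(C)O[C@H]3C2
A1 | alternative 1 | (E)-γ-bisabolene | CC1=CC/C(=C(\C)CCC=C(C)C)CC1
A2 | alternative 1 | (6R,10S)-10-bromo-β-chamigrene | C=C1CC[C@H](Br)C(C)(C)[C@@]12CCC(C)=CC2
A3 | alternative 2 | (1R,3S)-3-bromo-2,2-dimethyl-6-methylidenecyclohexane-1-carbaldehyde (bromo-γ-cyclocitral) | C=C1CC[C@H](Br)C(C)(C)[C@@H]1C=O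
A4 | alternative 2 | methyl vinyl ketone | CC(=O)C=C
A5 | alternative 2 | (6R,10S)-10-bromo-11,11-dimethyl-7-methylidenespiro[5.5]undec-1-en-3-one | C=C1CC[C@H](Br)C(C)(C)[C@@]12CCC(=O)C=C2
A6 | alternative 3 | 2-[(1R,3S)-3-bromo-2,2-dimethyl-6-methylidene-1-(3-oxobutyl)cyclohexyl]acetaldehyde | C=C1CC[C@H](Br)C(C)(C)[C@@]1(CC=O)CCC(C)=O
A7 | alternative 3 | (3R,6R,10S)-10-bromo-3-hydroxy-3,11,11-trimethyl-7-methylidenespiro[5.5]undecan-2-one | C=C1CC[C@H](Br)C(C)(C)[C@@]12CC[C@@](C)(O)C(=O)C2
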